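Ring B is cut at two opposite bonds, the ring-fusion bond C5–C10 and C8–C9, which unfolds the decalin into an acyclic 1,7,9-decatriene: a C9=C10 (E)-aryl enone carrying the C10 methyl, a C5–C8 (E,E)-1-silyloxydiene, and the C1–C4 chain between them. One intramolecular Diels–Alder reaction closes rings A and B and sets C5, C8, C9 and C10, steered by C3 and C4, which a catalytic nerylboration of pent-4-ynal installs. The precursor carries O3 and O8 as TBS ethers and the phenol as a methyl carbonate, which makes the enone more electron-poor and later triggers the C11 deoxygenation without any late acid step.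

Key step: step 15

Remarks. Atom numbers are those of the target: ring A = C1, C2, C3, C4, C5, C10; ring B = C5, C6, C7, C8, C9, C10; C11 = benzylic carbon; C12 = methylidene carbon; C1'–C4' = chain on C4. In bicyclic compounds α is the face that carries the C10 methyl group and β the other face. TBS = tert-butyldimethylsilyl; pin = pinacolato; (S)-TRIP = (S)-3,3'-bis(2,4,6-triisopropylphenyl)-1,1'-binaphthyl-2,2'-diyl hydrogen phosphate.
Assumption: the (R)-acid of this type sends an allyl group to the Re face of an aldehyde, so the (S)-acid is taken for the Si face of 4; if the sense is reversed for this pair, the other catalyst enantiomer is used.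

Step 1
Reactants: 1 nerol
Product: 2 2-[(2Z)-3,7-dimethylocta-2,6-dien-1-yl]-4,4,5,5-tetramethyl-1,3,2-dioxaborolane
Conditions: B2pin2, Pd(MeCN)4(BF4)2 (5 mol%), DMSO/MeOH, rt
Reagents that add atoms: bis(pinacolato)diboron, CC1(C)OB(OC1(C)C)B1OC(C)(C)C(C)(C)O1
Why: Palladium-catalysed borylation of an allylic alcohol through an η3-allyl complex should put boron on the unsubstituted terminus and keep the Z trisubstituted alkene, as is known for nerol and geraniol.

Step 2
Reactants: 3 pent-4-yn-1-ol
Product: 4 pent-4-ynal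
Conditions: DMP, NaHCO3, CH2Cl2, 0 °C → rt; used as a solution
Reagents that add atoms: none
Why: Dess–Martin oxidation stops at the aldehyde, and the volatile product is carried on without concentration.

Step 3
Reactants: 2 neryl pinacol boronate; 4 pent-4-ynal
Product: 6 (5R,6R)-6-ethenyl-6,10-dimethylundec-9-en-1-yn-5-ol, via pinacol borate 5 (not isolated)
Conditions: (S)-TRIP (5 mol%), 4 Å MS, PhMe, −30 → 0 °C; then aq. NaHCO3
Reagents that add atoms: none
Why: Brønsted acid-catalysed allylboration through a closed chair transition state, in which the Z boronate places its chain pseudo-axial and its methyl pseudo-equatorial on the γ-carbon (hydroxyl and chain syn, the relative configuration of C3 and C4), while the chiral acid selects the Si face of the aldehyde and so should set (5R,6R).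

Step 4
Reactants: 6 (5R,6R)-6-ethenyl-6,10-dimethylundec-9-en-1-yn-5-ol
Product: 7 tert-butyl{[(5R,6R)-6-ethenyl-6,10-dimethylundec-9-en-1-yn-5-yl]oxy}dimethylsilane
Conditions: TBSOTf, 2,6-lutidine, CH2Cl2, −78 → 0 °C
Reagents that add atoms: tert-butyldimethylsilyl trifluoromethanesulfonate, CC(C)(C)[Si](C)(C)OS(=O)(=O)C(F)(F)F
Why: A silyl triflate with a hindered base silylates the secondary carbinol next to the quaternary carbon, and the same group as on O8 allows one later deprotection.

Step 5
Reactants: 7 silyl ether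
Product: 9 tert-butyl{[(1E,5R,6R)-6-ethenyl-1-iodo-2,6,10-trimethylundeca-1,9-dien-5-yl]oxy}dimethylsilane, via alkenyldimethylalane 8 (not isolated)
Conditions: Me3Al, Cp2ZrCl2 (0.3 equiv), CH2Cl2, 0 °C → rt; then I2, THF, −30 °C
Reagents that add atoms: trimethylaluminium, C[Al](C)C; iodine, [I][I]
Why: Zirconium-catalysed syn carboalumination of the terminal alkyne (Negishi) puts the methyl on C10 and aluminium on C9, and iodinolysis with retention gives the E alkenyl iodide, while the alkenes do not react.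

Step 6
Reactants: 9 alkenyl iodide
Product: 11 (3R,4R,7E)-4-(tert-butyldimethylsilyloxy)-8-iodo-3,7-dimethyl-3-(4-methylpent-3-en-1-yl)oct-7-en-1-ol, via B-alkyl-9-BBN adduct 10 (not isolated)
Conditions: 9-BBN, THF, 0 °C → rt; then NaOH, H2O2, 0 °C
Reagents that add atoms: hydrogen peroxide, OO
Why: 9-BBN hydroborates only the monosubstituted alkene, with boron on the terminal carbon C6, leaves the two trisubstituted alkenes, and oxidation of the C–B bond gives the primary alcohol.

Step 7
Reactants: 11 primary alcohol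
Product: 12 (3R,4R,7E)-4-(tert-butyldimethylsilyloxy)-8-iodo-3,7-dimethyl-3-(4-methylpent-3-en-1-yl)oct-7-enal
Conditions: DMP, NaHCO3, CH2Cl2, 0 °C → rt
Reagents that add atoms: none
Why: Dess–Martin oxidation of a primary alcohol to the aldehyde, which has no epimerisable α-centre.

Step 8
Reactants: 12 aldehyde
Product: 13 (2E,5R,6R,9E)-6-(tert-butyldimethylsilyloxy)-10-iodo-5,9-dimethyl-5-(4-methylpent-3-en-1-yl)deca-2,9-dienal
Conditions: Ph3P=CHCHO, PhMe, 80 °C
Reagents that add atoms: (triphenylphosphoranylidene)acetaldehyde, O=CC=P(c1ccccc1)(c1ccccc1)c1ccccc1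
Why: Wittig olefination with a stabilised ylide adds C7 and C8 as the E enal and leaves the alkenyl iodide alone.

Step 9
Reactants: 13 enal
Product: 14 (1E,3E,5R,6R,9E)-1,6-bis(tert-butyldimethylsilyloxy)-10-iodo-5,9-dimethyl-5-(4-methylpent-3-en-1-yl)deca-1,3,9-triene
Conditions: TBSOTf, Et3N, Et2O, 0 °C → rt
Reagents that add atoms: tert-butyldimethylsilyl trifluoromethanesulfonate, CC(C)(C)[Si](C)(C)OS(=O)(=O)C(F)(F)F
Why: O-silylation of the s-trans enal and γ-deprotonation by the amine (soft enolisation) give the 1-silyloxydiene, the s-trans enal fixing C7=C8 as E and the quaternary C4 forcing C5=C6 to be E, and no ketone is yet present to compete.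

Step 10
Reactants: 15 methyl 3-formyl-4-hydroxybenzoate
Product: 16 methyl 3-bromo-5-formyl-4-hydroxybenzoate
Conditions: Br2, NaOAc, AcOH, rt
Reagents that add atoms: bromine, BrBr
Why: Electrophilic aromatic bromination goes to the only free position ortho to the hydroxyl group.

Step 11
Reactants: 16 bromophenol aldehyde
Product: 17 methyl 3-bromo-5-formyl-4-[(methoxycarbonyl)oxy]benzoate
Conditions: ClCO2Me, Et3N, CH2Cl2, 0 °C
Reagents that add atoms: methyl chloroformate, COC(=O)Cl
Why: O-acylation of the phenol gives a carbonate that withdraws electrons from the later aryl ketone, survives the zinc coupling and heat, serves as the leaving group in step 16 and spares the end game an acid-labile phenol protecting group.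

Step 12
Reactants: 17 carbonate aldehyde
Product: 18 3-bromo-5-(methoxycarbonyl)-2-[(methoxycarbonyl)oxy]benzoic acid
Conditions: NaClO2, NaH2PO4, 2-methyl-2-butene, t-BuOH/H2O, 0 °C → rt
Reagents that add atoms: sodium chlorite, [Na+].[O-]Cl=O
Why: Pinnick oxidation converts the aldehyde into the acid at a pH that leaves the carbonate and the ester intact.

Step 13
Reactants: 18 benzoic acid
Product: 19 methyl 3-bromo-5-(chlorocarbonyl)-4-[(methoxycarbonyl)oxy]benzoate
Conditions: (COCl)2, DMF (cat.), CH2Cl2, 0 °C → rt; used crude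
Reagents that add atoms: oxalyl chloride, O=C(Cl)C(Cl)=O
Why: Acid chloride formation through the chloroiminium salt, as known for ortho-acyloxybenzoic acids.

Step 14
Reactants: 14 iodo silyloxydiene; 19 acid chloride
Product: 22 methyl 3-bromo-5-[(2E,6R,7R,8E,10E)-6,11-bis(tert-butyldimethylsilyloxy)-3,7-dimethyl-7-(4-methylpent-3-en-1-yl)undeca-2,8,10-trienoyl]-4-[(methoxycarbonyl)oxy]benzoate, via alkenyllithium 20 (not isolated), via alkenylzinc chloride 21 (not isolated)
Conditions: t-BuLi (2.1 equiv), Et2O, −78 °C; ZnCl2, THF, −78 → 0 °C; then 19, Pd(PPh3)4 (5 mol%), THF, 0 °C → rt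
Reagents that add atoms: none
Why: Iodine–lithium exchange with retention, transmetalation to zinc and palladium-catalysed acylation (Negishi) give the E enone directly, since oxidative addition into the acyl chloride is far faster than into the aryl bromide and no alkoxide is formed next to the carbonate.

Step 15
Reactants: 22 triene
Product: 23 methyl 3-bromo-4-[(methoxycarbonyl)oxy]-5-{[3α,8α-bis(tert-butyldimethylsilyloxy)-4α,10α-dimethyl-4β-(4-methylpent-3-enyl)-5β,9β-H-trans-Δ6-octalin-9α-yl]carbonyl}benzoate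
Conditions: BHT (0.1 equiv), PhMe (0.01 M), sealed tube, 150 °C
Reagents that add atoms: none
Why: A concerted, asynchronous [4+2] cycloaddition joins the C5–C8 silyloxydiene (HOMO raised by O8) and the C9=C10 enone (LUMO lowered by the aroyl group with its carbonate-bearing ring), the closest known type being the intramolecular Diels–Alder reaction of 1,7,9-decatrienes with a terminally activated E dienophile to trans-decalins. Ring B closes as the new cyclohexene through both forming bonds (C5–C10 and C8–C9), and ring A closes as the fused six-membered ring that the C5–C10 bond completes around the C1–C4 tether folded as a chair. Suprafacial addition to the E enone fixes the C9 aroyl group cis to the C10 methyl, the endo position of the aroyl group (tether exo) gives H5 trans to the C10 methyl, and the E,E diene then places O8 cis to the aroyl group. The sense at C5 and C10 relative to C3 and C4 comes from the tether chair: the one with the C3 silyloxy group and the C4 chain equatorial and only the C4 methyl axial should be preferred over the one with oxygen and chain both axial and the chain syn-axial to the C10 methyl. The step needs endo/exo and diene-face selectivity; the first rests on the E dienophile with its aroyl group endo, the second on the C3/C4 pair and is the less secure, as is the reactivity of a β-methyl enone toward a diene next to the quaternary C4. A diene that is Z at C5=C6 cannot reach the s-cis form and should be left behind.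

Step 16
Reactants: 23 adduct
Product: 27 methyl 3-bromo-4-hydroxy-5-{[3α,8α-bis(tert-butyldimethylsilyloxy)-4α,10α-dimethyl-4β-(4-methylpent-3-enyl)-trans-Δ6-octalin-9α-yl]methyl}benzoate, via benzylic alkoxide 24 (not isolated), via benzylic methyl carbonate 25 (not isolated), via ortho-quinone methide 26 (not isolated)
Conditions: NaBH4 (excess), THF/H2O, 0 °C → rt (to 40 °C if needed)
Reagents that add atoms: none
Why: Hydride adds to the aryl ketone, the alkoxide takes over the neighbouring carbonate, the phenoxide expels methyl carbonate to give an ortho-quinone methide and a second hydride adds at C11 (the known reduction of ortho-acyloxyaryl ketones to ortho-alkylphenols), so no stereocenter remains at C11 and C9 is untouched.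

Step 17
Reactants: 27 bis(silyl ether)
Product: 28 methyl 3-bromo-4-hydroxy-5-{[3α,8α-dihydroxy-4α,10α-dimethyl-4β-(4-methylpent-3-enyl)-trans-Δ6-octalin-9α-yl]methyl}benzoate
Conditions: HF·pyridine, pyridine/THF, 0 °C → rt
Reagents that add atoms: none
Why: Buffered fluoride cleaves both secondary silyl ethers in one operation and spares the ester, the aryl bromide and the alkenes.

Step 18
Reactants: 28 diol
Product: 29 methyl 3-bromo-4-hydroxy-5-{[3α-hydroxy-4α,10α-dimethyl-4β-(4-methylpent-3-enyl)-8-oxo-trans-Δ6-octalin-9α-yl]methyl}benzoate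
Conditions: MnO2 (activated, excess), CH2Cl2, rt
Reagents that add atoms: none
Why: MnO2 oxidises only the allylic C8 carbinol to the enone, while the saturated, hindered C3 carbinol is inert.

Step 19
Reactants: 29 enone
Product: 30 methyl 3-bromo-4-hydroxy-5-{[3α-hydroxy-4α,10α-dimethyl-4β-(4-methylpent-3-enyl)-8-oxo-trans-decalin-9α-yl]methyl}benzoate
Conditions: [(Ph3P)CuH]6, H2O, PhMe, rt
Reagents that add atoms: none
Why: The copper hydride (Stryker) delivers hydride 1,4 to the enone only, so the C6–C7 bond is saturated without touching the chain alkene, the aryl bromide or the ester, and the equatorial C9 substituent is the stable epimer next to the ketone.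

Step 20
Reactants: 30 ketone
Product: 31 methyl 3-bromo-4-hydroxy-5-{[3α-hydroxy-4α,10α-dimethyl-8-methylidene-4β-(4-methylpent-3-enyl)-trans-decalin-9α-yl]methyl}benzoate
Conditions: Ph3PCH3Br, KOt-Bu (excess), THF, 0 → 50 °C
Reagents that add atoms: methyltriphenylphosphonium bromide, C[P+](c1ccccc1)(c1ccccc1)c1ccccc1.[Br-]
Why: Wittig methylenation of the C8 ketone installs C12, the phenoxide formed in the basic medium deactivating the para ester toward the ylide.

Step 21
Reactants: 31 alcohol
Product: 32 methyl 3-bromo-4-hydroxy-5-{[4α,10α-dimethyl-8-methylidene-4β-(4-methylpent-3-enyl)-3-oxo-trans-decalin-9α-yl]methyl}benzoate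
Conditions: DMP, NaHCO3, CH2Cl2, 0 °C → rt
Reagents that add atoms: none
Why: Buffered Dess–Martin oxidation of the equatorial C3 carbinol; the fully ortho- and para-substituted, electron-poor phenol offers no site for oxidation and the buffer keeps the phenol from adding to the methylidene group.

Step 22
Reactants: 32 ketone
Product: 33 methyl 3-bromo-4-hydroxy-5-{[3β-hydroxy-4α,10α-dimethyl-8-methylidene-4β-(4-methylpent-3-enyl)-trans-decalin-9α-yl]methyl}benzoate
Conditions: KBH(s-Bu)3 (excess), THF, −78 °C; then aq. NH4Cl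
Reagents that add atoms: none
Why: The bulky hydride adds along the equatorial trajectory, avoiding the syn-axial hydrogens on C1 and C5 as with 4,4-disubstituted 3-ketones of triterpenoids, and should give the axial 3β alcohol.

Step 23
Reactants: 33 axial alcohol
Product: 34 methyl 3-bromo-5-{[3α-bromo-4α,10α-dimethyl-8-methylidene-4β-(4-methylpent-3-enyl)-trans-decalin-9α-yl]methyl}-4-hydroxybenzoate
Conditions: CBr4, PPh3, PhMe, 0 → 40 °C
Reagents that add atoms: tetrabromomethane, BrC(Br)(Br)Br
Why: Appel reaction, in which bromide displaces the axial oxyphosphonium group from the rear (SN2) and should give the equatorial 3α bromide with inversion, as known for axial carbinols next to a quaternary carbon.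

Step 24
Reactants: 34 methyl ester
Product: 35 callophycoic acid H
Conditions: LiOH, THF/MeOH/H2O, rt → 40 °C; then dilute HCl to pH 3–4, 0 °C
Reagents that add atoms: lithium hydroxide, [Li+].[OH-]
Why: Saponification of the methyl ester; the equatorial bromide has no antiperiplanar hydrogen for elimination and its neopentyl-type carbon resists substitution, and the cold, mild acidification frees the acid without adding the phenol to the methylidene group.

Compound list
1 | nerol, (2Z)-3,7-dimethylocta-2,6-dien-1-ol | CC(C)=CCC/C(C)=C\CO | starting material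
2 | 2-[(2Z)-3,7-dimethylocta-2,6-dien-1-yl]-4,4,5,5-tetramethyl-1,3,2-dioxaborolane | CC(C)=CCC/C(C)=C\CB1OC(C)(C)C(C)(C)O1 | intermediate
3 | pent-4-yn-1-ol | C#CCCCO | starting material
4 | pent-4-ynal | C#CCCC=O | intermediate
5 | pinacol borate of 6 (B(pin) on the C5 oxygen) | C#CCC[C@@H](OB1OC(C)(C)C(C)(C)O1)[C@](C)(CCC=C(C)C)C=C | intermediate
6 | (5R,6R)-6-ethenyl-6,10-dimethylundec-9-en-1-yn-5-ol | C#CCC[C@@H](O)[C@](C)(CCC=C(C)C)C=C | intermediate
7 | tert-butyl{[(5R,6R)-6-ethenyl-6,10-dimethylundec-9-en-1-yn-5-yl]oxy}dimethylsilane | C#CCC[C@@H](O[Si](C)(C)C(C)(C)C)[C@](C)(CCC=C(C)C)C=C | intermediate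
8 | (E)-alkenyldimethylalane from 7 (AlMe2 on C9; new CH3 on C10) | C[Al](C)/C=C(\C)CC[C@@H](O[Si](C)(C)C(C)(C)C)[C@](C)(CCC=C(C)C)C=C | intermediate
9 | tert-butyl{[(1E,5R,6R)-6-ethenyl-1-iodo-2,6,10-trimethylundeca-1,9-dien-5-yl]oxy}dimethylsilane | I/C=C(\C)CC[C@@H](O[Si](C)(C)C(C)(C)C)[C@](C)(CCC=C(C)C)C=C | intermediate
10 | B-alkyl-9-borabicyclo[3.3.1]nonane from 9 (boron on C6; the former vinyl group) | I/C=C(\C)CC[C@@H](O[Si](C)(C)C(C)(C)C)[C@](C)(CCC=C(C)C)CCB1C2CCCC1CCC2 | intermediate
11 | (3R,4R,7E)-4-(tert-butyldimethylsilyloxy)-8-iodo-3,7-dimethyl-3-(4-methylpent-3-en-1-yl)oct-7-en-1-ol | I/C=C(\C)CC[C@@H](O[Si](C)(C)C(C)(C)C)[C@](C)(CCC=C(C)C)CCO | intermediate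
12 | (3R,4R,7E)-4-(tert-butyldimethylsilyloxy)-8-iodo-3,7-dimethyl-3-(4-methylpent-3-en-1-yl)oct-7-enal | I/C=C(\C)CC[C@@H](O[Si](C)(C)C(C)(C)C)[C@](C)(CCC=C(C)C)CC=O | intermediate
13 | (2E,5R,6R,9E)-6-(tert-butyldimethylsilyloxy)-10-iodo-5,9-dimethyl-5-(4-methylpent-3-en-1-yl)deca-2,9-dienal | I/C=C(\C)CC[C@@H](O[Si](C)(C)C(C)(C)C)[C@](C)(CCC=C(C)C)C/C=C/C=O | intermediate
14 | (1E,3E,5R,6R,9E)-1,6-bis(tert-butyldimethylsilyloxy)-10-iodo-5,9-dimethyl-5-(4-methylpent-3-en-1-yl)deca-1,3,9-triene | I/C=C(\C)CC[C@@H](O[Si](C)(C)C(C)(C)C)[C@](C)(CCC=C(C)C)/C=C/C=C/O[Si](C)(C)C(C)(C)C | intermediate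
15 | methyl 3-formyl-4-hydroxybenzoate | COC(=O)c1ccc(O)c(C=O)c1 | starting material
16 | methyl 3-bromo-5-formyl-4-hydroxybenzoate | COC(=O)c1cc(Br)c(O)c(C=O)c1 | intermediate
17 | methyl 3-bromo-5-formyl-4-[(methoxycarbonyl)oxy]benzoate | COC(=O)Oc1c(Br)cc(C(=O)OC)cc1C=O | intermediate
18 | 3-bromo-5-(methoxycarbonyl)-2-[(methoxycarbonyl)oxy]benzoic acid | COC(=O)Oc1c(Br)cc(C(=O)OC)cc1C(=O)O | intermediate
19 | methyl 3-bromo-5-(chlorocarbonyl)-4-[(methoxycarbonyl)oxy]benzoate | COC(=O)Oc1c(Br)cc(C(=O)OC)cc1C(Cl)=O | intermediate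
20 | alkenyllithium from 14 (Li in place of I) | [Li]/C=C(\C)CC[C@@H](O[Si](C)(C)C(C)(C)C)[C@](C)(CCC=C(C)C)/C=C/C=C/O[Si](C)(C)C(C)(C)C | intermediate
21 | alkenylzinc chloride from 14 (ZnCl in place of I) | Cl[Zn]/C=C(\C)CC[C@@H](O[Si](C)(C)C(C)(C)C)[C@](C)(CCC=C(C)C)/C=C/C=C/O[Si](C)(C)C(C)(C)C | intermediate
22 | methyl 3-bromo-5-[(2E,6R,7R,8E,10E)-6,11-bis(tert-butyldimethylsilyloxy)-3,7-dimethyl-7-(4-methylpent-3-en-1-yl)undeca-2,8,10-trienoyl]-4-[(methoxycarbonyl)oxy]benzoate | COC(=O)Oc1c(Br)cc(C(=O)OC)cc1C(=O)/C=C(\C)CC[C@@H](O[Si](C)(C)C(C)(C)C)[C@](C)(CCC=C(C)C)/C=C/C=C/O[Si](C)(C)C(C)(C)C | intermediate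
23 | methyl 3-bromo-4-[(methoxycarbonyl)oxy]-5-{[3α,8α-bis(tert-butyldimethylsilyloxy)-4α,10α-dimethyl-4β-(4-methylpent-3-enyl)-5β,9β-H-trans-Δ6-octalin-9α-yl]carbonyl}benzoate | CC(C)(C)[Si](C)(C)O[C@@H]1C=C[C@@H]2[C@@](C)(CCC=C(C)C)[C@H](O[Si](C)(C)C(C)(C)C)CC[C@@]2(C)[C@@H]1C(=O)c3cc(C(=O)OC)cc(Br)c3OC(=O)OC | intermediate
24 | C11 carbinol of 23 as its alkoxide (C11 configuration not defined; drawn as the alcohol) | CC(C)(C)[Si](C)(C)O[C@@H]1C=C[C@@H]2[C@@](C)(CCC=C(C)C)[C@H](O[Si](C)(C)C(C)(C)C)CC[C@@]2(C)[C@@H]1C(O)c3cc(C(=O)OC)cc(Br)c3OC(=O)OC | intermediate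
25 | C11 methyl carbonate with free phenol (carbonate shifted from the aryl oxygen to O11) | CC(C)(C)[Si](C)(C)O[C@@H]1C=C[C@@H]2[C@@](C)(CCC=C(C)C)[C@H](O[Si](C)(C)C(C)(C)C)CC[C@@]2(C)[C@@H]1C(OC(=O)OC)c3cc(C(=O)OC)cc(Br)c3O | intermediate
26 | ortho-quinone methide (C11=C exocyclic to the 2-bromo-4-(methoxycarbonyl)cyclohexa-2,4-dienone ring) | CC(C)(C)[Si](C)(C)O[C@@H]1C=C[C@@H]2[C@@](C)(CCC=C(C)C)[C@H](O[Si](C)(C)C(C)(C)C)CC[C@@]2(C)[C@@H]1C=C3C=C(C(=O)OC)C=C(Br)C3=O | intermediate
27 | methyl 3-bromo-4-hydroxy-5-{[3α,8α-bis(tert-butyldimethylsilyloxy)-4α,10α-dimethyl-4β-(4-methylpent-3-enyl)-trans-Δ6-octalin-9α-yl]methyl}benzoate | CC(C)(C)[Si](C)(C)O[C@@H]1C=C[C@@H]2[C@@](C)(CCC=C(C)C)[C@H](O[Si](C)(C)C(C)(C)C)CC[C@@]2(C)[C@@H]1Cc3cc(C(=O)OC)cc(Br)c3O | intermediate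
28 | methyl 3-bromo-4-hydroxy-5-{[3α,8α-dihydroxy-4α,10α-dimethyl-4β-(4-methylpent-3-enyl)-trans-Δ6-octalin-9α-yl]methyl}benzoate | O[C@@H]1C=C[C@@H]2[C@@](C)(CCC=C(C)C)[C@H](O)CC[C@@]2(C)[C@@H]1Cc3cc(C(=O)OC)cc(Br)c3O | intermediate
29 | methyl 3-bromo-4-hydroxy-5-{[3α-hydroxy-4α,10α-dimethyl-4β-(4-methylpent-3-enyl)-8-oxo-trans-Δ6-octalin-9α-yl]methyl}benzoate | O=C1C=C[C@@H]2[C@@](C)(CCC=C(C)C)[C@H](O)CC[C@@]2(C)[C@@H]1Cc3cc(C(=O)OC)cc(Br)c3O | intermediate
30 | methyl 3-bromo-4-hydroxy-5-{[3α-hydroxy-4α,10α-dimethyl-4β-(4-methylpent-3-enyl)-8-oxo-trans-decalin-9α-yl]methyl}benzoate | O=C1CC[C@@H]2[C@@](C)(CCC=C(C)C)[C@H](O)CC[C@@]2(C)[C@@H]1Cc3cc(C(=O)OC)cc(Br)c3O | intermediate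
31 | methyl 3-bromo-4-hydroxy-5-{[3α-hydroxy-4α,10α-dimethyl-8-methylidene-4β-(4-methylpent-3-enyl)-trans-decalin-9α-yl]methyl}benzoate | C=C1CC[C@@H]2[C@@](C)(CCC=C(C)C)[C@H](O)CC[C@@]2(C)[C@@H]1Cc3cc(C(=O)OC)cc(Br)c3O | intermediate
32 | methyl 3-bromo-4-hydroxy-5-{[4α,10α-dimethyl-8-methylidene-4β-(4-methylpent-3-enyl)-3-oxo-trans-decalin-9α-yl]methyl}benzoate | C=C1CC[C@@H]2[C@@](C)(CCC=C(C)C)C(=O)CC[C@@]2(C)[C@@H]1Cc3cc(C(=O)OC)cc(Br)c3O | intermediate
33 | methyl 3-bromo-4-hydroxy-5-{[3β-hydroxy-4α,10α-dimethyl-8-methylidene-4β-(4-methylpent-3-enyl)-trans-decalin-9α-yl]methyl}benzoate (axial carbinol) | C=C1CC[C@@H]2[C@@](C)(CCC=C(C)C)[C@@H](O)CC[C@@]2(C)[C@@H]1Cc3cc(C(=O)OC)cc(Br)c3O | intermediate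
34 | methyl 3-bromo-5-{[3α-bromo-4α,10α-dimethyl-8-methylidene-4β-(4-methylpent-3-enyl)-trans-decalin-9α-yl]methyl}-4-hydroxybenzoate (equatorial bromide) | C=C1CC[C@@H]2[C@@](C)(CCC=C(C)C)[C@H](Br)CC[C@@]2(C)[C@@H]1Cc3cc(C(=O)OC)cc(Br)c3O | intermediate
35 | callophycoic acid H, 3-bromo-5-{[(3R,4R,5S,9R,10S)-3-bromo-4,10-dimethyl-8-methylidene-4-(4-methylpent-3-enyl)decalin-9-yl]methyl}-4-hydroxybenzoic acid (target numbering) | C=C1CC[C@@H]2[C@@](C)(CCC=C(C)C)[C@H](Br)CC[C@@]2(C)[C@@H]1Cc1cc(C(=O)O)cc(Br)c1O | target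

Total step count: 24. Longest linear sequence: 19 steps (steps 1, 3 to 9 and 14 to 24); step 2 and steps 10 to 13 are side branches.

Steps most likely to fail

Step 15. The cycloaddition may be too slow below the temperature at which the silyl dienol ether is lost or the enone isomerises. The C3/C4 pair may also discriminate the two diene faces only weakly. The fallback replaces the pericyclic step by a stepwise polar annulation at low temperature and sets out from 22. Me2AlCl in CH2Cl2 at −78 °C should trigger an intramolecular vinylogous Mukaiyama–Michael addition of C5 to C10 through the s-cis diene, and the aluminium enolate at C9 then closes ring B by aldol addition to the C8 aldehyde. Work-up gives the 8-hydroxy ketone F1, and TBSOTf with 2,6-lutidine brings it back to the route at 23. The low temperature should also widen the preference between the two tether chairs.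

Step 23. Elimination toward C2=C3 or a 1,2-shift of the axial C4 methyl from the oxyphosphonium ion may outrun rear-side attack at the neopentyl-type C3. The fallback separates activation and displacement and sets out from 33. Tf2O and pyridine in CH2Cl2 at −40 °C give the bis(triflate) F2, in which the axial C3 carbinol and the phenol are both sulfonylated. Bu4NBr in PhMe at −20 → 0 °C displaces the alkyl triflate with inversion to give the aryl triflate bromide F3. The LiOH conditions of step 24 then cleave the aryl triflate together with the methyl ester, and the route is rejoined at 35.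

Step 16. After hydride addition the carbinol may not collapse to the quinone methide, because the phenoxide is stabilised by the para ester or because the silyl group shifts from O8 to O11. The hindered ketone may also take up hydride too slowly. The fallback removes the oxygen through a diazene instead of a quinone methide and sets out from 23. Excess TsNHNH2 in EtOH at 70 °C forms the tosylhydrazone F4, the hydrazide also cleaving the aryl carbonate. Catecholborane in CHCl3 at 0 °C followed by NaOAc·3H2O at 60 °C reduces the C=N bond and expels sulfinate and nitrogen, and the route is rejoined at 27.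

Further compounds
F1 | step 15 | 8-hydroxy ketone, the O8-desilylated form of 23 | O[C@@H]1C=C[C@@H]2[C@@](C)(CCC=C(C)C)[C@H](O[Si](C)(C)C(C)(C)C)CC[C@@]2(C)[C@@H]1C(=O)c3cc(C(=O)OC)cc(Br)c3OC(=O)OC
F2 | step 23 | bis(triflate) of 33 (axial C3 triflate and aryl triflate) | C=C1CC[C@@H]2[C@@](C)(CCC=C(C)C)[C@@H](OS(=O)(=O)C(F)(F)F)CC[C@@]2(C)[C@@H]1Cc3cc(C(=O)OC)cc(Br)c3OS(=O)(=O)C(F)(F)F
F3 | step 23 | aryl triflate of 34 (equatorial C3 bromide) | C=C1CC[C@@H]2[C@@](C)(CCC=C(C)C)[C@H](Br)CC[C@@]2(C)[C@@H]1Cc3cc(C(=O)OC)cc(Br)c3OS(=O)(=O)C(F)(F)F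
F4 | step 16 | C11 tosylhydrazone of the free phenol derived from 23 | CC(C)(C)[Si](C)(C)O[C@@H]1C=C[C@@H]2[C@@](C)(CCC=C(C)C)[C@H](O[Si](C)(C)C(C)(C)C)CC[C@@]2(C)[C@@H]1C(=NNS(=O)(=O)c4ccc(C)cc4)c3cc(C(=O)OC)cc(Br)c3O
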